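Read outward from the ring oxygen, rings B and D show one and the same order of atoms: O-bearing fusion carbon, C–OAr, C–OH, C–H, C–OH, second fusion carbon. Both rings are therefore cut at the C(OH)–CH bond beside the aryloxy carbon, which leaves the dioxin C=C and the furan C2=C3 bond as central alkenes of two trienes on a ring C core. In one operation base turns two α-aryloxyacetyl chloride arms into ketenes, and each ketene carbon bonds to the CH2 end of the adjacent 1-methoxyvinyl group, closing B and D as phenols. The precursor is a furan-fused 1,4-benzodioxine carrying, on each heterocyclic C=C, one methoxyvinyl group and one (3,5-dimethoxyphenoxy)acetyl chloride arm.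

Key step: step 11

**Labels.** A and E are the two phenoxy rings (A on B, E on D). B is the outer ring of the dibenzodioxin, C the central benzene ring and D the outer ring of the dibenzofuran. The core is numbered as a benzofuran (O1, C2, C3, C3a, C4 to C7, C7a), and O4 and O5 are the oxygens on C4 and C5. The dioxine carbon on O4 becomes the ring B fusion carbon next to C–OH. The dioxine carbon on O5 becomes the fusion carbon next to C–OAr.

**Assumption.** The target has no stereocentre. Compounds 8 and 9 are racemic, and 14, 16, 17 and 18 are carried as diastereomer mixtures, because every sp3 centre is erased in step 5 or step 11.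

**Design remarks.**
- The dioxine is made from a C3 unit that already has the oxidation level of the ring. No radical bromination is then needed on a core whose C7–H is as nucleophilic as a phloroglucinol ether.
- The free diacid is never generated next to the enol ethers.
- From 11 to 18, no aqueous phase below pH 7 is used, and chromatography is done only on basic Al2O3 or Et3N-deactivated silica.

## Route

Step 1
Reactants: 1 3,4,5-trimethoxyphenol; 2 methyl propiolate
Product: 3 methyl (E)-3-(3,4,5-trimethoxyphenoxy)acrylate
Conditions: DABCO (10 mol %), CH2Cl2, 0 °C to rt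
Reagents that add atoms: methyl propiolate (2), C#CC(=O)OC
Why: Amine-catalysed oxa-Michael addition of a phenol to an alkynoate is reliable and should give the E-β-aryloxyacrylate, and the symmetric phenol 1 makes both ortho positions equivalent for step 2.

Step 2
Reactants: 3 methyl (E)-3-(3,4,5-trimethoxyphenoxy)acrylate
Product: 4 methyl 4,5,6-trimethoxy-1-benzofuran-3-carboxylate
Conditions: Pd(OAc)2 (10 mol %), PPh3 (10 mol %), AgO2CCF3 (2.2 equiv), PhH, 110 °C, sealed tube
Reagents that add atoms: none
Why: Intramolecular dehydrogenative Heck (Fujiwara–Moritani-type) cyclisation of 3-aryloxyacrylates with divalent palladium and a silver oxidant is a known entry to benzofuran-3-carboxylates, and the two equivalent ortho C–H bonds sit on a very electron-rich ring that favours electrophilic palladation.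

Step 3
Reactants: 4 methyl 4,5,6-trimethoxy-1-benzofuran-3-carboxylate
Product: 6 methyl 4,5-dihydroxy-6-methoxy-1-benzofuran-3-carboxylate, via cyclic chloroborate 5 (not isolated)
Conditions: BCl3 (3.5 equiv), CH2Cl2, −78 °C to rt; then H2O
Reagents that add atoms: none
Why: Lewis-acid aryl methyl ether cleavage in which BCl3 held on the C3 ester carbonyl reaches the peri 4-OMe and the boron aryloxide then takes the adjacent 5-OMe by closing the five-membered borate 5 (the pattern known for 2,3,4-trimethoxyaryl carbonyl compounds), while the 6-OMe, the only methoxy group with a free ortho position and hence coplanar and least basic, should remain.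

Step 4
Reactants: 6 methyl 4,5-dihydroxy-6-methoxy-1-benzofuran-3-carboxylate; 7 methyl 3-bromo-2-oxopropanoate (methyl bromopyruvate)
Product: 8 racemic tricyclic hemiketal (6 with the bridge O5–CH2–C(OH)(CO2Me)–O4)
Conditions: K2CO3 (1.05 equiv), acetone, Ar, 0 °C to rt, 7 added slowly
Reagents that add atoms: methyl bromopyruvate (7), COC(=O)C(=O)CBr
Why: Williamson alkylation by an α-bromoketone followed by spontaneous hemiketalisation, in which the 4-OH is hydrogen-bonded to and shielded by the peri ester so that O5 (also the more basic oxygen) should take the CH2 carbon and O4 then adds to the very electrophilic keto ester, placing the ester-bearing carbon on O4 as ring B requires, the racemic hemiketal centre being erased in step 5.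

Step 5
Reactants: 8 racemic tricyclic hemiketal
Product: 10 dioxine diester (methyl 6-methoxy-1-benzofuran-3-carboxylate with the bridge O5–CH=C(CO2Me)–O4), via anomeric trifluoroacetate 9 (not isolated)
Conditions: (CF3CO)2O (1.5 equiv), pyridine (4 equiv), CH2Cl2, 0 °C; then Et3N (3 equiv), rt
Reagents that add atoms: none
Why: Acylative dehydration, the protocol used to aromatise the hydroxythiazolines obtained from bromopyruvate in the modified Hantzsch synthesis, turns the tertiary hemiketal into a leaving group and amine-induced elimination should give the push–pull alkene without any oxidant that could attack C7–H.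

Step 6
Reactants: 10 dioxine diester
Product: 11 bis(1-methoxyvinyl) core (both CO2Me groups of 10 converted into C(OMe)=CH2)
Conditions: Cp2TiMe2 (5 equiv), toluene, 75 °C, dark; filtration through basic Al2O3
Reagents that add atoms: Cp2TiMe2, C[Ti+2]C.c1cc[cH-]c1.c1cc[cH-]c1
Why: Petasis methylenation, in which thermally released Cp2Ti=CH2 converts aryl and vinylogous esters into methyl enol ethers through an oxatitanacyclobutane under non-acidic conditions, is applied while the two ring esters are the only carbonyl groups in the molecule.

Step 7
Reactants: 11 bis(1-methoxyvinyl) core; 12 ethyl glyoxylate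
Product: 14 bis(α-hydroxy ester) (CH(OH)CO2Et at furan C2 and at the dioxine carbon on O5; diastereomer mixture), via dilithio species 13 (not isolated)
Conditions: n-BuLi (2.3 equiv), THF, −78 °C, 1 h; then 12 (freshly cracked, 4 equiv), −78 °C; pH 7 phosphate buffer
Reagents that add atoms: ethyl glyoxylate (12), CCOC(=O)C=O
Why: Heteroatom-directed lithiation followed by 1,2-addition to an aldehyde, since the furan C2–H and the dioxine C–H are each α to a ring oxygen and beside a coordinating methoxyvinyl group and such positions are metalated by n-BuLi at −78 °C, where the arene C7–H between two oxygens is slow to react and the lithiodioxine does not ring-open, the two carbinol centres forming without control and being erased in step 11.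

Step 8
Reactants: 14 bis(α-hydroxy ester); 15 3,5-dimethoxyphenol
Product: 16 bis(α-aryloxy ester) (each OH of 14 replaced by 3,5-dimethoxyphenoxy; diastereomer mixture)
Conditions: 15 (3 equiv), PPh3 (3.2 equiv), DIAD (3.0 equiv, added last, dropwise), toluene, 0 °C to rt
Reagents that add atoms: 3,5-dimethoxyphenol (15), COc1cc(O)cc(OC)c1
Why: Double Mitsunobu etherification works well on secondary α-hydroxy esters, the neutral medium spares the enol ethers, slow addition of DIAD to excess PPh3 keeps free azo compound away from the electron-rich dienes, and inversion at each centre is irrelevant because the mixture is carried on.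

Step 9
Reactants: 16 bis(α-aryloxy ester)
Product: 17 dipotassium dicarboxylate of 16
Conditions: KOSiMe3 (2.2 equiv), THF, rt; salt precipitated with Et2O and dried in vacuo
Reagents that add atoms: KOSiMe3, [K+].C[Si](C)(C)[O-]
Why: Anhydrous ester cleavage with a silanolate delivers the carboxylate salt directly, so the free acid, which could protonate the neighbouring enol ether and be trapped as a lactone ketal, is never formed.

Step 10
Reactants: 17 dipotassium dicarboxylate
Product: 18 bis(acid chloride) (core bearing two 1-methoxyvinyl groups plus two CH(OAr)COCl arms; diastereomer mixture)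
Conditions: 2-chloro-1,3-dimethylimidazolinium chloride (2.1 equiv), 18-crown-6 (10 mol %), ClCH2CH2Cl, −10 °C to 0 °C; filtered under Ar, solution used at once
Reagents that add atoms: 2-chloro-1,3-dimethylimidazolinium chloride, CN1CC[N+](C)=C1Cl.[Cl-]
Why: Chloroamidinium (Vilsmeier-type) activation, in which the carboxylate attacks C2 of the imidazolinium ion and chloride then displaces the urea from the acyl carbon, is free of protons and amines, so it should form neither HCl nor ketene, and the reagent is too weak a carbon electrophile to acylate enol ethers as oxalyl chloride would.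

Step 11
Reactants: 18 bis(acid chloride)
Product: 21 heptamethyl ether of the target (free OH only on the carbon next to C–OAr in ring B and in ring D), via bis(ketene) 19 (not isolated), via bis(cyclohexadienone) 20 (not isolated)
Conditions: solution of 18 added over 10 h (syringe pump) to Et3N (10 equiv), toluene, 80 °C, final concentration about 1 mM
Reagents that add atoms: none
Why: Proposed new method: Et3N removes the doubly activated CH(OAr) proton of each arm with loss of chloride, which erases both stereocentres of 18 and gives aryloxy(heteroaryl)ketenes 19 in which C=C=O, the ring double bond and the methoxyvinyl group make up a 1,3,5-triene whose central alkene is fixed Z by the heterocycle. Ring B (on the dioxin C=C) and ring D (on the furan C2=C3) each close by a thermal disrotatory 6π electrocyclisation to a six-membered carbocycle that joins the ketene carbonyl carbon to the vinyl CH2, and base-mediated tautomerisation of dienone 20 gives phenols with OAr, OH, H and OMe already in the order of the target. The closest known reaction type is the dienylketene-to-phenol closure that ends the Danheiser and Moore benzannulations and the amine-induced cyclisation of activated hexa-3,5-dienoic acids, whereas a 1,4-dioxin or benzofuran 2,3-bond as central alkene, an aryloxy group on the ketene and two closures in one molecule have not been shown. The dioxin C=C is a plain enediol diether and the benzofuran 2,3-bond is the most alkene-like bond of that system, so little aromaticity is lost in the transition state, and a stepwise attack of the nucleophilic enol ether carbon on the ketene or acyl chloride would make the same bond. No stereocentre is formed. Closure must outrun ketene dimerisation, intermolecular [2+2] addition and acylation of phenols already formed, which is secured by the cis-1,2 placement that makes closure unimolecular, by the strain of any intramolecular [2+2] adduct, and by feeding 18 slowly into excess hot base so that acylating species stay at trace concentration.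

Step 12
Reactants: 21 heptamethyl ether
Product: 22 phlorofucofuroeckol A
Conditions: BBr3 (25 equiv), CH2Cl2, −78 °C to rt; then H2O, 0 °C; handled under Ar
Reagents that add atoms: none
Why: Exhaustive BBr3 cleavage of aryl methyl ethers is standard for phloroglucinol-derived polyethers, and the diaryl ether, dibenzofuran and dibenzodioxin C–O bonds offer bromide no sp3 carbon and should survive.

## Compound list

1 | 3,4,5-trimethoxyphenol | COc1cc(O)cc(OC)c1OC | starting material
2 | methyl propiolate | C#CC(=O)OC | starting material
3 | methyl (E)-3-(3,4,5-trimethoxyphenoxy)acrylate | COC(=O)/C=C/Oc1cc(OC)c(OC)c(OC)c1 | intermediate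
4 | methyl 4,5,6-trimethoxy-1-benzofuran-3-carboxylate | COC(=O)c1coc2cc(OC)c(OC)c(OC)c12 | intermediate
5 | cyclic chloroborate of 6 (O4–B(Cl)–O5), not isolated | COC(=O)c1coc2cc(OC)c3OB(Cl)Oc3c12 | intermediate
6 | methyl 4,5-dihydroxy-6-methoxy-1-benzofuran-3-carboxylate | COC(=O)c1coc2cc(OC)c(O)c(O)c12 | intermediate
7 | methyl 3-bromo-2-oxopropanoate | COC(=O)C(=O)CBr | starting material
8 | racemic hemiketal, bridge O5–CH2–C(OH)(CO2Me)–O4 | COC(=O)c1coc2cc(OC)c3OCC(O)(C(=O)OC)Oc3c12 | intermediate
9 | racemic anomeric trifluoroacetate of 8, not isolated | COC(=O)c1coc2cc(OC)c3OCC(OC(=O)C(F)(F)F)(C(=O)OC)Oc3c12 | intermediate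
10 | dioxine diester, bridge O5–CH=C(CO2Me)–O4 | COC(=O)c1coc2cc(OC)c3OC=C(C(=O)OC)Oc3c12 | intermediate
11 | bis(1-methoxyvinyl) core | COC(=C)c1coc2cc(OC)c3OC=C(C(=C)OC)Oc3c12 | intermediate
12 | ethyl glyoxylate | CCOC(=O)C=O | starting material
13 | dilithio species (Li at furan C2 and at the dioxine carbon on O5), not isolated | [Li]c1oc2cc(OC)c3OC([Li])=C(C(=C)OC)Oc3c2c1C(=C)OC | intermediate
14 | bis(α-hydroxy ester), diastereomer mixture | CCOC(=O)C(O)c1oc2cc(OC)c3OC(C(O)C(=O)OCC)=C(C(=C)OC)Oc3c2c1C(=C)OC | intermediate
15 | 3,5-dimethoxyphenol | COc1cc(O)cc(OC)c1 | starting material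
16 | bis(α-aryloxy ester), diastereomer mixture | CCOC(=O)C(Oc1cc(OC)cc(OC)c1)c1oc2cc(OC)c3OC(C(Oc4cc(OC)cc(OC)c4)C(=O)OCC)=C(C(=C)OC)Oc3c2c1C(=C)OC | intermediate
17 | dipotassium dicarboxylate, diastereomer mixture | [K+].[K+].[O-]C(=O)C(Oc1cc(OC)cc(OC)c1)c1oc2cc(OC)c3OC(C(Oc4cc(OC)cc(OC)c4)C([O-])=O)=C(C(=C)OC)Oc3c2c1C(=C)OC | intermediate
18 | bis(acid chloride), precursor of the key step, diastereomer mixture | COc1cc2oc(C(Oc3cc(OC)cc(OC)c3)C(Cl)=O)c(C(=C)OC)c2c2OC(C(=C)OC)=C(C(Oc3cc(OC)cc(OC)c3)C(Cl)=O)Oc12 | intermediate
19 | bis(ketene), not isolated | COc1cc2oc(C(Oc3cc(OC)cc(OC)c3)=C=O)c(C(=C)OC)c2c2OC(C(=C)OC)=C(C(Oc3cc(OC)cc(OC)c3)=C=O)Oc12 | intermediate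
20 | bis(cyclohexadienone), not isolated | COc1cc2OC3=C(Oc4cc(OC)cc(OC)c4)C(=O)CC(OC)=C3c2c2OC3=C(OC)CC(=O)C(Oc4cc(OC)cc(OC)c4)=C3Oc12 | intermediate
21 | heptamethyl ether of the target, product of the key step | COc1cc(OC)cc(Oc2c(O)cc(OC)c3c2Oc2c(OC)cc4oc5c(Oc6cc(OC)cc(OC)c6)c(O)cc(OC)c5c4c2O3)c1 | intermediate
22 | phlorofucofuroeckol A | Oc1cc(O)cc(Oc2c(O)cc(O)c3c2Oc2c(O)cc4oc5c(Oc6cc(O)cc(O)c6)c(O)cc(O)c5c4c2O3)c1 | target

Total step count: 12. Longest linear sequence: 12 steps (from 1 to 22).

## Steps most likely to fail

**Step 11.**
- What may go wrong: the slower closure, probably the one on the furan side, may lose out to ketene oligomerisation or to acylation of the phenol formed first. The enol ethers may also be lost before closure.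
- Fallback: it sets out from 16 and comes back at 22. It makes the same two C(OH)–CH bonds by known polar chemistry and also bypasses steps 9 and 10.
- Brief treatment with dilute aqueous HCl in THF hydrolyses both enol ethers to the diacetyl diester F1.
- Excess t-BuOK in THF then brings about a double intramolecular Claisen (Dieckmann-type) condensation of each methyl ketone enolate onto the neighbouring arm ester. This reaction type is known to turn 2-acetylarylacetates into resorcinol rings, and aromatisation drives it to the pentamethyl ether with four free hydroxyls F2.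
- BBr3 as in step 12 then gives 22.

**Step 4.**
- What may go wrong: the wrong catechol oxygen may be alkylated first (poor regioselectivity), or the bromopyruvate may self-condense under base.
- Fallback: it sets out from 3 and comes back at 8. It fixes the O5–CH2 bond by construction and leaves BCl3 only one ether to cleave.
- AlCl3 in CH2Cl2 cleaves the out-of-plane central methoxy group of symmetric 3 to methyl (E)-3-(4-hydroxy-3,5-dimethoxyphenoxy)acrylate F3.
- Ac2O and pyridine give its acetate F4.
- The conditions of step 2 give methyl 5-acetoxy-4,6-dimethoxy-1-benzofuran-3-carboxylate F5.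
- K2CO3 in MeOH frees methyl 5-hydroxy-4,6-dimethoxy-1-benzofuran-3-carboxylate F6, whose only free oxygen is O5.
- Alkylation with 7 (K2CO3, acetone) gives the aryloxypyruvate F7.
- BCl3 then removes the peri 4-O-methyl group, and the freed O4 closes onto the ketone to give 8.

**Step 7.**
- What may go wrong: the second metalation may be incomplete, C7–H may be metalated in competition, the lithiated dioxine may ring-open by loss of phenoxide, or partly polymeric glyoxylate may add poorly.
- Fallback: it sets out from 10 and comes back at 14. It marks the two carbons while the esters can still direct the base.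
- TMPMgCl·LiCl (THF, −40 °C) gives the bis(chloromagnesio) diester F8, and I2 converts it into the diiodo diester F9.
- Cp2TiMe2 as in step 6 gives the diiodo bis(enol ether) F10.
- Iodine–magnesium exchange with iPrMgCl·LiCl (THF, −40 °C) gives the bis(Grignard) reagent F11. It is metalated only at the marked carbons and is less prone to β-elimination than 13.
- Addition of F11 to 12 gives 14.

## Further compounds

F1 | step 11 | diacetyl diester (both C(OMe)=CH2 groups of 16 hydrolysed to acetyl) | CCOC(=O)C(Oc1cc(OC)cc(OC)c1)c1oc2cc(OC)c3OC(C(Oc4cc(OC)cc(OC)c4)C(=O)OCC)=C(C(C)=O)Oc3c2c1C(C)=O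
F2 | step 11 | pentamethyl ether of the target with four free hydroxyls on rings B and D | COc1cc(OC)cc(Oc2c(O)cc(O)c3c2Oc2c(OC)cc4oc5c(Oc6cc(OC)cc(OC)c6)c(O)cc(O)c5c4c2O3)c1
F3 | step 4 | methyl (E)-3-(4-hydroxy-3,5-dimethoxyphenoxy)acrylate | COC(=O)/C=C/Oc1cc(OC)c(O)c(OC)c1
F4 | step 4 | methyl (E)-3-(4-acetoxy-3,5-dimethoxyphenoxy)acrylate | COC(=O)/C=C/Oc1cc(OC)c(OC(C)=O)c(OC)c1
F5 | step 4 | methyl 5-acetoxy-4,6-dimethoxy-1-benzofuran-3-carboxylate | COC(=O)c1coc2cc(OC)c(OC(C)=O)c(OC)c12
F6 | step 4 | methyl 5-hydroxy-4,6-dimethoxy-1-benzofuran-3-carboxylate | COC(=O)c1coc2cc(OC)c(O)c(OC)c12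
F7 | step 4 | methyl 4,6-dimethoxy-5-(3-methoxy-2,3-dioxopropoxy)-1-benzofuran-3-carboxylate | COC(=O)C(=O)COc1c(OC)cc2occ(C(=O)OC)c2c1OC
F8 | step 7 | bis(chloromagnesio) diester | COC(=O)c1c([Mg]Cl)oc2cc(OC)c3OC([Mg]Cl)=C(C(=O)OC)Oc3c12
F9 | step 7 | diiodo diester | COC(=O)c1c(I)oc2cc(OC)c3OC(I)=C(C(=O)OC)Oc3c12
F10 | step 7 | diiodo bis(enol ether) | COC(=C)c1c(I)oc2cc(OC)c3OC(I)=C(C(=C)OC)Oc3c12
F11 | step 7 | bis(Grignard) reagent | COC(=C)c1c([Mg]Cl)oc2cc(OC)c3OC([Mg]Cl)=C(C(=C)OC)Oc3c12
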